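**Plan**

- Cuts, in retrosynthetic order: the lactone C1(=O)–O bond; C16–C17 (alkyne plus enal, the 15Z alkene being a half-hydrogenated alkyne); ring C at C22 (N–C22 and C2–C22, Mannich) and C2–C3 (Claisen); ring B at N–C5 (aza-Michael); the arm at C4=C5, C5–C6 (two Wittig reactions) and C15–C16 (alkyne homologation); last C9–C8 and C13–C14.
- Enabling feature: cyclopentane ring A carries three contiguous stereocentres, the N-bearing spiro carbon C9, ring carbon C13 and exocyclic C14 (CHCH3), with N cis to the C14 arm. C13 and C9 are the β- and α-carbons of 1-nitrocyclopentene, so an aldehyde enamine at C13 and then an acrylate at C9 assemble the triad in one flask, with the nitro group as latent amine.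
- Forward order: ring A is bought as cyclopentene; three-component coupling; C15 aldehyde to alkyne; ester arm lengthened to the C3–C5 enoate; ring B (piperidine) on nitro reduction; ring C by Claisen/Mannich/dehydration; C17–C21 chain joined by alkynylation; Z-alkene; ring D (15-membered lactone) last.
- Stereochemistry: C13/C14 from the (S)-prolinol silyl ether catalyst; C9 from C13 (acrylate enters anti to the arm); C5 from a reversible aza-Michael closure; C17 from (R,R)-ProPhenol/zinc; 15Z from syn hydrogenation; the C18=C19 geometry from syn stannylcupration and retentive tin-to-chlorine exchange.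

Key step: step 3

Remark on locants: C1–C22 are the target's positions (C1 lactone carbonyl, C2=C3, C5 N–CH, C9 spiro carbon, C13, C14 CHCH3, C15=C16, C17 carbinol, C18=C19(Cl), C21 OCH2, C22 NCH2).

Assumption: the (R,R) antipode of ProPhenol is taken to deliver the zinc acetylide to the Re face of enal 26, the sense it shows in other aldehyde alkynylations; if the sense is reversed on this substrate the (S,S) ligand is used.

Silyl ether 20 is a catalogue compound.

**Route**

Step 1
Reactants: 1 cyclopentene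
Product: 2 rac-trans-chloro(2-nitrocyclopentyl)mercury
Conditions: HgCl2, NaNO2, H2O, rt
Reagents that add atoms: mercury dichloride, Cl[Hg]Cl; sodium nitrite, [Na+].[O-]N=O
Why: Nitromercuration, in which nitrite opens the mercurinium ion anti, places nitrogen and mercury on adjacent ring carbons ready for elimination.

Step 2
Reactants: 2 rac-trans-chloro(2-nitrocyclopentyl)mercury
Product: 3 1-nitrocyclopentene
Conditions: 2.5 M NaOH (aq), CH2Cl2, rt
Reagents that add atoms: none
Why: Base-induced demercuration (E1cB through the nitronate with loss of mercury metal) gives the conjugated nitroalkene.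

Step 3
Reactants: 3 1-nitrocyclopentene; 4 propanal; 5 methyl acrylate
Product: 7 methyl 3-{(1S,2R)-1-nitro-2-[(2R)-1-oxopropan-2-yl]cyclopentyl}propanoate, via γ-nitro aldehyde 6 (not isolated)
Conditions: 4 (3 equiv), (S)-α,α-diphenylprolinol trimethylsilyl ether (10 mol %), PhCO2H (10 mol %), toluene, 0 °C → rt; excess 4 removed in vacuo; then 5 (3 equiv), 1,1,3,3-tetramethylguanidine (0.3 equiv), MeCN, 0 °C; AcOH quench
Reagents that add atoms: none
Why: The catalyst and propanal form the E-enamine, which adds to the β-carbon (C13) of 3 through the acyclic synclinal transition state and is hydrolysed to 6; the guanidine then deprotonates C9–H of either epimer of 6 to one planar nitronate, which adds to methyl acrylate, the ester enolate being protonated by the next molecule of 6. The closest known reactions are the secondary-amine-catalysed Michael addition of aldehydes to nitroalkenes and the base-mediated Michael addition of a secondary nitroalkane to an acrylate, here run consecutively in one flask. No ring is closed; the bonds C13–C14 and C9–C8 are formed. C13 and C14 are set together by the (S)-catalyst, whose diphenyl(silyloxy)methyl group shields one enamine face and gives the syn pair, and C9 is set by the new C13 side chain, which blocks one face of the nitronate so that the acrylate enters trans to it and nitrogen ends cis to the C14 arm. The step needs the C14 configuration α to the aldehyde to survive the basic second stage; this is secured because the base is substoichiometric and is buffered as the nitronate by the far more acidic nitroalkane until 6 is consumed, after which it is quenched with AcOH, and because excess propanal is removed before the base is added.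

Step 4
Reactants: 7 methyl 3-{(1S,2R)-1-nitro-2-[(2R)-1-oxopropan-2-yl]cyclopentyl}propanoate
Product: 8 methyl 3-{(1S,2R)-2-[(2R)-but-3-yn-2-yl]-1-nitrocyclopentyl}propanoate
Conditions: dimethyl (1-diazo-2-oxopropyl)phosphonate, K2CO3, MeOH, 0 °C → rt
Reagents that add atoms: dimethyl (1-diazo-2-oxopropyl)phosphonate, CC(=O)C(=[N+]=[N-])P(=O)(OC)OC
Why: Ohira–Bestmann homologation (diazomethylphosphonate addition, then 1,2-shift in the alkylidene carbene) turns the epimerisable aldehyde into the terminal alkyne under mild carbonate conditions and so fixes C14 as a stable propargylic centre.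

Step 5
Reactants: 8 methyl 3-{(1S,2R)-2-[(2R)-but-3-yn-2-yl]-1-nitrocyclopentyl}propanoate
Product: 9 3-{(1S,2R)-2-[(2R)-but-3-yn-2-yl]-1-nitrocyclopentyl}propanal
Conditions: i-Bu2AlH (1.1 equiv), CH2Cl2, −78 °C; MeOH, aq. KNaC4H4O6
Reagents that add atoms: none
Why: Half-reduction of the ester with i-Bu2AlH stops at the aluminium hemiacetal at −78 °C, a temperature at which the tertiary nitro group and the alkyne are inert.

Step 6
Reactants: 9 3-{(1S,2R)-2-[(2R)-but-3-yn-2-yl]-1-nitrocyclopentyl}propanal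
Product: 11 4-{(1S,2R)-2-[(2R)-but-3-yn-2-yl]-1-nitrocyclopentyl}butanal, via enol ether 10 (not isolated)
Conditions: Ph3P(CH2OMe)Cl, KN(SiMe3)2, THF, 0 °C; then 2 M HCl, THF, rt
Reagents that add atoms: (methoxymethyl)triphenylphosphonium chloride, COC[P+](c1ccccc1)(c1ccccc1)c1ccccc1.[Cl-]; water, O
Why: Wittig methoxymethylenation and acid hydrolysis of the enol ether is the standard one-carbon aldehyde homologation and supplies C5, the nitro group having no α-hydrogen for the ylide to attack.

Step 7
Reactants: 11 4-{(1S,2R)-2-[(2R)-but-3-yn-2-yl]-1-nitrocyclopentyl}butanal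
Product: 12 ethyl (2E)-6-{(1S,2R)-2-[(2R)-but-3-yn-2-yl]-1-nitrocyclopentyl}hex-2-enoate
Conditions: Ph3P=CHCO2Et, CH2Cl2, rt
Reagents that add atoms: ethyl (triphenylphosphoranylidene)acetate, CCOC(=O)C=P(c1ccccc1)(c1ccccc1)c1ccccc1
Why: Wittig olefination with the stabilised ylide gives the (E)-enoate that serves as Michael acceptor for ring B.

Step 8
Reactants: 12 ethyl (2E)-6-{(1S,2R)-2-[(2R)-but-3-yn-2-yl]-1-nitrocyclopentyl}hex-2-enoate
Product: 14 ethyl 2-{(1R,5S,7R)-1-[(2R)-but-3-yn-2-yl]-6-azaspiro[4.5]decan-7-yl}acetate, via amino enoate 13 (not isolated)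
Conditions: Zn dust, AcOH, THF, rt → 50 °C; aq. NaHCO3 work-up; EtOH, 40 °C
Reagents that add atoms: none
Why: Dissolving-metal reduction of the tertiary nitro group spares enoate and alkyne, and the freed amine closes ring B by 6-exo-trig aza-Michael addition, which, being reversible, should settle C5 (R) in the chair that holds both the C4 ester arm and the branched C13 equatorial.

Step 9
Reactants: 14 ethyl 2-{(1R,5S,7R)-1-[(2R)-but-3-yn-2-yl]-6-azaspiro[4.5]decan-7-yl}acetate
Product: 15 tert-butyl 4-{(1R,5S,7R)-1-[(2R)-but-3-yn-2-yl]-6-azaspiro[4.5]decan-7-yl}-3-oxobutanoate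
Conditions: t-BuOAc, LiN(i-Pr)2 (5 equiv), THF, −78 °C; add 14, −78 → −30 °C; AcOH
Reagents that add atoms: tert-butyl acetate, CC(=O)OC(C)(C)C
Why: Crossed Claisen condensation with excess lithium enolate of tert-butyl acetate acylates at the ethyl ester and parks the product as its enolate, while the hindered N–H and the alkyne (as acetylide) stay spectators.

Step 10
Reactants: 15 tert-butyl 4-{(1R,5S,7R)-1-[(2R)-but-3-yn-2-yl]-6-azaspiro[4.5]decan-7-yl}-3-oxobutanoate
Product: 16 tert-butyl (1S,2R,9a'R)-2-[(2R)-but-3-yn-2-yl]-8'-oxooctahydrospiro[cyclopentane-1,4'-quinolizine]-7'-carboxylate (C7' epimers and enol)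
Conditions: aq. CH2O (37 %), EtOH, rt
Reagents that add atoms: formaldehyde, C=O
Why: Intramolecular Mannich reaction, in which the N-methyleneiminium ion from the secondary amine is trapped 6-endo by the β-keto ester enol at C2, closes ring C and brings in C22; the C2 centre is of no consequence as it becomes sp2.

Step 11
Reactants: 16 tert-butyl (1S,2R,9a'R)-2-[(2R)-but-3-yn-2-yl]-8'-oxooctahydrospiro[cyclopentane-1,4'-quinolizine]-7'-carboxylate
Product: 17 tert-butyl (1S,2R,9a'R)-2-[(2R)-but-3-yn-2-yl]-8'-hydroxyoctahydrospiro[cyclopentane-1,4'-quinolizine]-7'-carboxylate (mixture at C7' and C8')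
Conditions: NaBH4, MeOH, −20 °C
Reagents that add atoms: none
Why: Borohydride reduction takes the ketone of the β-keto ester and leaves the tert-butyl ester, the new carbinol configuration being irrelevant.

Step 12
Reactants: 17 tert-butyl (1S,2R,9a'R)-2-[(2R)-but-3-yn-2-yl]-8'-hydroxyoctahydrospiro[cyclopentane-1,4'-quinolizine]-7'-carboxylate
Product: 19 tert-butyl (1S,2R,9a'R)-2-[(2R)-but-3-yn-2-yl]-1',2',3',6',9',9a'-hexahydrospiro[cyclopentane-1,4'-quinolizine]-7'-carboxylate, via mesylate 18 (not isolated)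
Conditions: MsCl, Et3N, CH2Cl2, 0 °C; then DBU, rt
Reagents that add atoms: none
Why: Mesylation followed by E1cB elimination through the ester enolate puts the double bond at C2=C3 in conjugation with the ester, whichever carbinol epimer is present.

Step 13
Reactants: 20 tert-butyl(but-3-yn-1-yloxy)dimethylsilane
Product: 22 methyl 5-[(tert-butyldimethylsilyl)oxy]pent-2-ynoate, via lithium acetylide 21 (not isolated)
Conditions: n-BuLi, THF, −78 °C; ClCO2Me, −78 → 0 °C
Reagents that add atoms: methyl chloroformate, COC(=O)Cl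
Why: C-acylation of the lithium acetylide with a chloroformate installs C17 as the ester that activates the alkyne for cuprate addition.

Step 14
Reactants: 22 methyl 5-[(tert-butyldimethylsilyl)oxy]pent-2-ynoate
Product: 23 methyl (2E)-5-[(tert-butyldimethylsilyl)oxy]-3-(trimethylstannyl)pent-2-enoate
Conditions: Me3SnCu(SPh)Li (from Me3SnSnMe3, MeLi, PhSCu), MeOH (1.7 equiv), THF, −100 → −78 °C
Reagents that add atoms: lithium (phenylthio)(trimethylstannyl)cuprate, [Li+].C[Sn](C)(C)[Cu-]Sc1ccccc1
Why: Stannylcupration of the ynoate is a syn addition, and with the proton source present at low temperature the vinylcopper is quenched before it can isomerise, so tin lands on C19 cis to H18, which is the (E)-geometry.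

Step 15
Reactants: 23 methyl (2E)-5-[(tert-butyldimethylsilyl)oxy]-3-(trimethylstannyl)pent-2-enoate
Product: 24 methyl (2E)-3-chloro-5-[(tert-butyldimethylsilyl)oxy]pent-2-enoate
Conditions: CuCl2 (2.2 equiv), THF, 0 °C → rt
Reagents that add atoms: copper dichloride, Cl[Cu]Cl
Why: Chlorodestannylation of an alkenylstannane with CuCl2 proceeds with retention, so chlorine takes the place of tin trans to the ester carbon.

Step 16
Reactants: 24 methyl (2E)-3-chloro-5-[(tert-butyldimethylsilyl)oxy]pent-2-enoate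
Product: 25 (2E)-3-chloro-5-[(tert-butyldimethylsilyl)oxy]pent-2-en-1-ol
Conditions: i-Bu2AlH (2.2 equiv), CH2Cl2, −78 °C
Reagents that add atoms: none
Why: 1,2-Reduction of the conjugated ester with i-Bu2AlH gives the allylic alcohol without touching the vinylic chloride or the silyl ether.

Step 17
Reactants: 25 (2E)-3-chloro-5-[(tert-butyldimethylsilyl)oxy]pent-2-en-1-ol
Product: 26 (2E)-3-chloro-5-[(tert-butyldimethylsilyl)oxy]pent-2-enal
Conditions: MnO2, CH2Cl2, rt; used at once
Reagents that add atoms: none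
Why: Allylic oxidation with MnO2 is neutral and heterogeneous, which should keep the β-chloro enal from isomerising about its double bond before use.

Step 18
Reactants: 19 tert-butyl (1S,2R,9a'R)-2-[(2R)-but-3-yn-2-yl]-1',2',3',6',9',9a'-hexahydrospiro[cyclopentane-1,4'-quinolizine]-7'-carboxylate; 26 (2E)-3-chloro-5-[(tert-butyldimethylsilyl)oxy]pent-2-enal
Product: 28 tert-butyl (1S,2R,9a'R)-2-[(2R,5S,6E)-7-chloro-9-[(tert-butyldimethylsilyl)oxy]-5-hydroxynon-6-en-3-yn-2-yl]-1',2',3',6',9',9a'-hexahydrospiro[cyclopentane-1,4'-quinolizine]-7'-carboxylate, via alkynylzinc 27 (not isolated)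
Conditions: Me2Zn (3 equiv), (R,R)-ProPhenol (20 mol %), Ph3P=O (40 mol %), toluene, 0 °C; then 26 (1.5 equiv), 0 °C → rt
Reagents that add atoms: none
Why: Dinuclear zinc–ProPhenol-catalysed alkynylation of an enal adds the alkynylzinc 1,2 within the chiral pocket to the Re face of 26, forming C16–C17 and setting C17 (S at this stage, R once C16 is olefinic).

Step 19
Reactants: 28 the propargylic alcohol of step 18
Product: 29 tert-butyl (1S,2R,9a'R)-2-[(2S,3Z,5R,6E)-7-chloro-9-[(tert-butyldimethylsilyl)oxy]-5-hydroxynona-3,6-dien-2-yl]-1',2',3',6',9',9a'-hexahydrospiro[cyclopentane-1,4'-quinolizine]-7'-carboxylate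
Conditions: H2 (1 atm), Pd/CaCO3 poisoned with Pb(OAc)2, quinoline, EtOAc, rt
Reagents that add atoms: none
Why: Alkyne semihydrogenation on poisoned palladium delivers both hydrogens to one face and gives the (15Z)-alkene, the trisubstituted enoate and the vinylic chloride reacting much more slowly on this catalyst.

Step 20
Reactants: 29 the (Z)-allylic alcohol of step 19
Product: 31 (1S,2R,9a'R)-2-[(2S,3Z,5R,6E)-5-[(tert-butyldimethylsilyl)oxy]-7-chloro-9-hydroxynona-3,6-dien-2-yl]-1',2',3',6',9',9a'-hexahydrospiro[cyclopentane-1,4'-quinolizine]-7'-carboxylic acid, via tris-silyl ester 30 (not isolated)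
Conditions: TBSOTf, 2,6-lutidine, CH2Cl2, 0 °C → rt; then NH4F, MeOH/H2O, rt
Reagents that add atoms: tert-butyldimethylsilyl trifluoromethanesulfonate, CC(C)(C)[Si](C)(C)OS(=O)(=O)C(F)(F)F
Why: Silyl triflate silylates C17–OH and converts the tert-butyl ester into a silyl ester with loss of isobutene (silyl-transfer ester cleavage), and mild fluoride then frees the acid and the primary C21 hydroxyl but not the hindered secondary silyl ether, so no acid touches the doubly allylic carbinol.

Step 21
Reactants: 31 the seco acid of step 20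
Product: 32 17-O-(tert-butyldimethylsilyl) ether of the target macrolactone
Conditions: DCC, DMAP, DMAP·HCl, CHCl3, reflux, slow addition at high dilution
Reagents that add atoms: none
Why: Carbodiimide macrolactonisation under Keck–Boden conditions closes ring D through the only free hydroxyl, the proton source suppressing N-acylurea formation and the Z-alkene and ring C holding the two ends near each other.

Step 22
Reactants: 32 17-O-(tert-butyldimethylsilyl) ether of the target macrolactone
Product: 33 target macrolactone CNP0129639.4 (5R,9S,13R,14S,17R; 15Z; chlorine trans to C17 across C18=C19)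
Conditions: HF·pyridine, pyridine, THF, 0 °C → rt
Reagents that add atoms: none
Why: Buffered fluoride desilylation removes the last silyl ether without ionising the doubly allylic alcohol or opening the lactone.

**Compound list**

1 | cyclopentene | C1=CCCC1 | starting material
2 | rac-trans-chloro(2-nitrocyclopentyl)mercury | [O-][N+](=O)[C@@H]1CCC[C@H]1[Hg]Cl | intermediate
3 | 1-nitrocyclopentene | [O-][N+](=O)C1=CCCC1 | intermediate
4 | propanal | CCC=O | starting material
5 | methyl acrylate | C=CC(=O)OC | starting material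
6 | (2R)-2-[(1R)-2-nitrocyclopentyl]propanal (both epimers at the nitro carbon) | O=C[C@H](C)[C@H]1CCCC1[N+](=O)[O-] | intermediate
7 | methyl 3-{(1S,2R)-1-nitro-2-[(2R)-1-oxopropan-2-yl]cyclopentyl}propanoate | O=C[C@H](C)[C@H]1CCC[C@]1([N+](=O)[O-])CCC(=O)OC | intermediate
8 | methyl 3-{(1S,2R)-2-[(2R)-but-3-yn-2-yl]-1-nitrocyclopentyl}propanoate | C#C[C@H](C)[C@H]1CCC[C@]1([N+](=O)[O-])CCC(=O)OC | intermediate
9 | 3-{(1S,2R)-2-[(2R)-but-3-yn-2-yl]-1-nitrocyclopentyl}propanal | C#C[C@H](C)[C@H]1CCC[C@]1([N+](=O)[O-])CCC=O | intermediate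
10 | (1S,2R)-2-[(2R)-but-3-yn-2-yl]-1-(4-methoxybut-3-en-1-yl)-1-nitrocyclopentane (E/Z mixture) | C#C[C@H](C)[C@H]1CCC[C@]1([N+](=O)[O-])CCC=COC | intermediate
11 | 4-{(1S,2R)-2-[(2R)-but-3-yn-2-yl]-1-nitrocyclopentyl}butanal | C#C[C@H](C)[C@H]1CCC[C@]1([N+](=O)[O-])CCCC=O | intermediate
12 | ethyl (2E)-6-{(1S,2R)-2-[(2R)-but-3-yn-2-yl]-1-nitrocyclopentyl}hex-2-enoate | C#C[C@H](C)[C@H]1CCC[C@]1([N+](=O)[O-])CCC/C=C/C(=O)OCC | intermediate
13 | ethyl (2E)-6-{(1S,2R)-1-amino-2-[(2R)-but-3-yn-2-yl]cyclopentyl}hex-2-enoate | C#C[C@H](C)[C@H]1CCC[C@]1(N)CCC/C=C/C(=O)OCC | intermediate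
14 | ethyl 2-{(1R,5S,7R)-1-[(2R)-but-3-yn-2-yl]-6-azaspiro[4.5]decan-7-yl}acetate | C#C[C@H](C)[C@H]1CCC[C@]12CCC[C@@H](N2)CC(=O)OCC | intermediate
15 | tert-butyl 4-{(1R,5S,7R)-1-[(2R)-but-3-yn-2-yl]-6-azaspiro[4.5]decan-7-yl}-3-oxobutanoate | C#C[C@H](C)[C@H]1CCC[C@]12CCC[C@@H](N2)CC(=O)CC(=O)OC(C)(C)C | intermediate
16 | tert-butyl (1S,2R,9a'R)-2-[(2R)-but-3-yn-2-yl]-8'-oxooctahydrospiro[cyclopentane-1,4'-quinolizine]-7'-carboxylate (C7' epimers) | C#C[C@H](C)[C@H]1CCC[C@]12CCC[C@@H]3CC(=O)C(C(=O)OC(C)(C)C)CN23 | intermediate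
17 | tert-butyl (1S,2R,9a'R)-2-[(2R)-but-3-yn-2-yl]-8'-hydroxyoctahydrospiro[cyclopentane-1,4'-quinolizine]-7'-carboxylate (mixture at C7', C8') | C#C[C@H](C)[C@H]1CCC[C@]12CCC[C@@H]3CC(O)C(C(=O)OC(C)(C)C)CN23 | intermediate
18 | tert-butyl (1S,2R,9a'R)-2-[(2R)-but-3-yn-2-yl]-8'-(methanesulfonyloxy)octahydrospiro[cyclopentane-1,4'-quinolizine]-7'-carboxylate (mixture at C7', C8') | C#C[C@H](C)[C@H]1CCC[C@]12CCC[C@@H]3CC(OS(C)(=O)=O)C(C(=O)OC(C)(C)C)CN23 | intermediate
19 | tert-butyl (1S,2R,9a'R)-2-[(2R)-but-3-yn-2-yl]-1',2',3',6',9',9a'-hexahydrospiro[cyclopentane-1,4'-quinolizine]-7'-carboxylate | C#C[C@H](C)[C@H]1CCC[C@]12CCC[C@@H]3CC=C(C(=O)OC(C)(C)C)CN23 | intermediate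
20 | tert-butyl(but-3-yn-1-yloxy)dimethylsilane | C#CCCO[Si](C)(C)C(C)(C)C | starting material
21 | lithium acetylide of 20 | [Li]C#CCCO[Si](C)(C)C(C)(C)C | intermediate
22 | methyl 5-[(tert-butyldimethylsilyl)oxy]pent-2-ynoate | COC(=O)C#CCCO[Si](C)(C)C(C)(C)C | intermediate
23 | methyl (2E)-5-[(tert-butyldimethylsilyl)oxy]-3-(trimethylstannyl)pent-2-enoate | COC(=O)/C=C(/[Sn](C)(C)C)CCO[Si](C)(C)C(C)(C)C | intermediate
24 | methyl (2E)-3-chloro-5-[(tert-butyldimethylsilyl)oxy]pent-2-enoate | COC(=O)/C=C(/Cl)CCO[Si](C)(C)C(C)(C)C | intermediate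
25 | (2E)-3-chloro-5-[(tert-butyldimethylsilyl)oxy]pent-2-en-1-ol | OC/C=C(/Cl)CCO[Si](C)(C)C(C)(C)C | intermediate
26 | (2E)-3-chloro-5-[(tert-butyldimethylsilyl)oxy]pent-2-enal | O=C/C=C(/Cl)CCO[Si](C)(C)C(C)(C)C | intermediate
27 | methylzinc acetylide of 19 | C[Zn]C#C[C@H](C)[C@H]1CCC[C@]12CCC[C@@H]3CC=C(C(=O)OC(C)(C)C)CN23 | intermediate
28 | tert-butyl (1S,2R,9a'R)-2-[(2R,5S,6E)-7-chloro-9-[(tert-butyldimethylsilyl)oxy]-5-hydroxynon-6-en-3-yn-2-yl]-1',2',3',6',9',9a'-hexahydrospiro[cyclopentane-1,4'-quinolizine]-7'-carboxylate | C[C@@H](C#C[C@@H](O)/C=C(/Cl)CCO[Si](C)(C)C(C)(C)C)[C@H]1CCC[C@]12CCC[C@@H]3CC=C(C(=O)OC(C)(C)C)CN23 | intermediate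
29 | tert-butyl (1S,2R,9a'R)-2-[(2S,3Z,5R,6E)-7-chloro-9-[(tert-butyldimethylsilyl)oxy]-5-hydroxynona-3,6-dien-2-yl]-1',2',3',6',9',9a'-hexahydrospiro[cyclopentane-1,4'-quinolizine]-7'-carboxylate | C[C@@H](/C=C\[C@@H](O)/C=C(/Cl)CCO[Si](C)(C)C(C)(C)C)[C@H]1CCC[C@]12CCC[C@@H]3CC=C(C(=O)OC(C)(C)C)CN23 | intermediate
30 | tert-butyldimethylsilyl ester of the 17,21-bis-O-(tert-butyldimethylsilyl) seco acid | C[C@@H](/C=C\[C@@H](O[Si](C)(C)C(C)(C)C)/C=C(/Cl)CCO[Si](C)(C)C(C)(C)C)[C@H]1CCC[C@]12CCC[C@@H]3CC=C(C(=O)O[Si](C)(C)C(C)(C)C)CN23 | intermediate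
31 | (1S,2R,9a'R)-2-[(2S,3Z,5R,6E)-5-[(tert-butyldimethylsilyl)oxy]-7-chloro-9-hydroxynona-3,6-dien-2-yl]-1',2',3',6',9',9a'-hexahydrospiro[cyclopentane-1,4'-quinolizine]-7'-carboxylic acid | C[C@@H](/C=C\[C@@H](O[Si](C)(C)C(C)(C)C)/C=C(/Cl)CCO)[C@H]1CCC[C@]12CCC[C@@H]3CC=C(C(=O)O)CN23 | intermediate
32 | 17-O-(tert-butyldimethylsilyl) ether of the target macrolactone | C[C@H]1/C=C\[C@@H](O[Si](C)(C)C(C)(C)C)/C=C(/Cl)CCOC(=O)C2=CC[C@H]3CCC[C@]4(CCC[C@H]14)N3C2 | intermediate
33 | target macrolactone CNP0129639.4 | C[C@H]1/C=C\[C@@H](O)/C=C(/Cl)CCOC(=O)C2=CC[C@H]3CCC[C@]4(CCC[C@H]14)N3C2 | target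

**Count**

Total: 22 steps. Longest linear sequence: 17 steps (1–12, then 18–22); the C17–C21 branch is steps 13–17.

**Steps most likely to fail**

1. Step 3. The α-methyl aldehyde may enolise during the basic second stage and lose the C14 configuration, or the nitronate may show too little facial bias. Fallback, setting out from 6 and returning at 7: the enamine Michael reaction of 3 and 4 is run alone and 6 is reduced in the same flask with NaBH4 to (2R)-2-[(1R)-2-nitrocyclopentyl]propan-1-ol F1. With no aldehyde left, F1 is treated with 5 and a full equivalent of DBU in MeCN, the nitronate again adding anti to the C13 arm, to give methyl 3-{(1S,2R)-2-[(2R)-1-hydroxypropan-2-yl]-1-nitrocyclopentyl}propanoate F2. Dess–Martin oxidation of F2 under non-basic conditions then gives 7.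

2. Step 18. The dinuclear zinc catalyst may be slowed by the basic amine of 19, facial selectivity at C17 may be poor, or the acetylide may attack the chlorine-bearing carbon by addition–elimination. Fallback, setting out from 19 and 26 and returning at 28: alkynylzinc 27 is added to 26 with Ti(Oi-Pr)4 and no chiral ligand, giving the C17-epimeric mixture of 28 F3. MnO2 oxidises it to the ynone tert-butyl (1S,2R,9a'R)-2-[(2R,6E)-7-chloro-9-[(tert-butyldimethylsilyl)oxy]-5-oxonon-6-en-3-yn-2-yl]-1',2',3',6',9',9a'-hexahydrospiro[cyclopentane-1,4'-quinolizine]-7'-carboxylate F4. Corey–Bakshi–Shibata reduction with (S)-Me-CBS and catecholborane at −78 °C, the alkynyl group acting as the small substituent, should then give 28.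

3. Step 19. Hydrogenation may run on to the saturated chain or cleave the vinylic C–Cl bond. Fallback, setting out from 19 and returning at 29, so that no hydrogenation is needed once the chloroalkene is present: 19 is iodinated with N-iodosuccinimide and catalytic AgNO3 to the 1-iodoalkyne tert-butyl (1S,2R,9a'R)-2-[(2R)-4-iodobut-3-yn-2-yl]-1',2',3',6',9',9a'-hexahydrospiro[cyclopentane-1,4'-quinolizine]-7'-carboxylate F5. Diimide (2-nitrobenzenesulfonylhydrazide, Et3N) reduces it cis to the (Z)-vinyl iodide tert-butyl (1S,2R,9a'R)-2-[(2R,3Z)-4-iodobut-3-en-2-yl]-1',2',3',6',9',9a'-hexahydrospiro[cyclopentane-1,4'-quinolizine]-7'-carboxylate F6. Nozaki–Hiyama–Kishi coupling of F6 with 26 (CrCl2, catalytic NiCl2, chiral sulfonamide ligand, THF) keeps the Z geometry and gives 29, the C17 epimer being removed by chromatography if the ligand control is incomplete.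

**Further compounds**

F1 | step 3 | (2R)-2-[(1R)-2-nitrocyclopentyl]propan-1-ol (both epimers at the nitro carbon) | OC[C@H](C)[C@H]1CCCC1[N+](=O)[O-]
F2 | step 3 | methyl 3-{(1S,2R)-2-[(2R)-1-hydroxypropan-2-yl]-1-nitrocyclopentyl}propanoate | OC[C@H](C)[C@H]1CCC[C@]1([N+](=O)[O-])CCC(=O)OC
F3 | step 18 | C17-epimeric mixture of 28 | C[C@@H](C#CC(O)/C=C(/Cl)CCO[Si](C)(C)C(C)(C)C)[C@H]1CCC[C@]12CCC[C@@H]3CC=C(C(=O)OC(C)(C)C)CN23
F4 | step 18 | tert-butyl (1S,2R,9a'R)-2-[(2R,6E)-7-chloro-9-[(tert-butyldimethylsilyl)oxy]-5-oxonon-6-en-3-yn-2-yl]-1',2',3',6',9',9a'-hexahydrospiro[cyclopentane-1,4'-quinolizine]-7'-carboxylate | C[C@@H](C#CC(=O)/C=C(/Cl)CCO[Si](C)(C)C(C)(C)C)[C@H]1CCC[C@]12CCC[C@@H]3CC=C(C(=O)OC(C)(C)C)CN23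
F5 | step 19 | tert-butyl (1S,2R,9a'R)-2-[(2R)-4-iodobut-3-yn-2-yl]-1',2',3',6',9',9a'-hexahydrospiro[cyclopentane-1,4'-quinolizine]-7'-carboxylate | IC#C[C@H](C)[C@H]1CCC[C@]12CCC[C@@H]3CC=C(C(=O)OC(C)(C)C)CN23
F6 | step 19 | tert-butyl (1S,2R,9a'R)-2-[(2R,3Z)-4-iodobut-3-en-2-yl]-1',2',3',6',9',9a'-hexahydrospiro[cyclopentane-1,4'-quinolizine]-7'-carboxylate | I/C=C\[C@H](C)[C@H]1CCC[C@]12CCC[C@@H]3CC=C(C(=O)OC(C)(C)C)CN23
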